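**Retrosynthetic overview**
1. Target 15 comes from global hydrogenolysis of the perbenzylated tridepside 14 (three benzyl ethers, one benzyl ester).
2. 14 comes from the B–C depside ester: didepside acid 10 plus benzyl orsellinate 12 (ring C, from orsellinic acid 11).
3. 10 comes from the A–B depside ester: ring A acid 5 plus orcylaldehyde 6 (ring B, CHO as latent CO2H), then 2-O-benzylation and Pinnick oxidation.
4. 5 comes from a proposed new carboxylate-directed ortho C–H methoxylation of acid 4 (forms the C6–OMe bond of ring A); 4 comes from commercial acid 1.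
5. No ring is built; the three benzene rings are bought and joined in the order A, then A–B, then A–B–C.

Assumption: the target has no stereocentre (achiral aromatic tridepside), so "single enantiomer" is taken as the constitution exactly as drawn; 1, 6 and 11 are bought.

**Route**

Step 1
Reactants: 1 3,4-dimethoxy-2-methylbenzoic acid
Product: 2 3,4-dihydroxy-2-methylbenzoic acid
Conditions: BBr3 (3.5 equiv), CH2Cl2, −78 °C to rt; then H2O
Reagents that add atoms: none
Why: BBr3 demethylation of aryl methyl ethers (Lewis acid complexation, bromide SN2 at methyl) frees the catechol so that it can carry hydrogenolysable groups instead of methyl.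

Step 2
Reactants: 2 3,4-dihydroxy-2-methylbenzoic acid
Product: 3 benzyl 3,4-bis(benzyloxy)-2-methylbenzoate
Conditions: BnBr (3.5 equiv), K2CO3 (4 equiv), DMF, 60 °C
Reagents that add atoms: benzyl bromide, BrCc1ccccc1
Why: Williamson etherification of both phenoxides and SN2 alkylation of the carboxylate go to completion with excess benzyl bromide in DMF.

Step 3
Reactants: 3 benzyl 3,4-bis(benzyloxy)-2-methylbenzoate
Product: 4 3,4-bis(benzyloxy)-2-methylbenzoic acid
Conditions: NaOH (aq), THF/MeOH, 60 °C; then aq. HCl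
Reagents that add atoms: sodium hydroxide, [Na+].[OH-]
Why: Saponification (acyl–oxygen cleavage) of a benzoate with only one ortho substituent is facile and leaves the benzyl ethers untouched.

Step 4
Reactants: 4 3,4-bis(benzyloxy)-2-methylbenzoic acid
Product: 5 3,4-bis(benzyloxy)-6-methoxy-2-methylbenzoic acid
Conditions: Pd(OAc)2 (10 mol%), N-acetylglycine (20 mol%), KOAc (30 mol%), PhI(OAc)2 (1.5 equiv), MeOH, 60 °C
Reagents that add atoms: methanol, CO
Why: Proposed new method: free-carboxylate-directed ortho C–H methoxylation. The potassium carboxylate of 4 binds divalent palladium through one oxygen, and the N-acyl amino acid ligand mediates concerted metalation–deprotonation at C6–H, the only ortho C–H because C2 carries the methyl group, to give a five-membered palladacycle. PhI(OAc)2 oxidises this to tetravalent palladium, acetate is exchanged for methoxide from the solvent, and C–OMe reductive elimination releases 5, which has no ortho C–H left and cannot over-react. The closest known reaction types are the palladium-catalysed carboxylate-directed ortho C–H hydroxylation of benzoic acids and the amide-directed C–H alkoxylation with PhI(OAc)2 in alcohols; direct methoxylation directed by a free carboxylic acid is the untested part.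

Step 5
Reactants: 5 3,4-bis(benzyloxy)-6-methoxy-2-methylbenzoic acid; 6 2,4-dihydroxy-6-methylbenzaldehyde
Product: 8 4-formyl-3-hydroxy-5-methylphenyl 3,4-bis(benzyloxy)-6-methoxy-2-methylbenzoate, via ring A acyl trifluoroacetate 7 (not isolated)
Conditions: (CF3CO)2O (3 equiv), toluene, 0 °C to rt
Reagents that add atoms: none
Why: Mixed-anhydride (acylium-type) esterification suits the doubly ortho-substituted acid, and the 4-OH of 6 is acylated because the 2-OH is locked in a hydrogen bond to the formyl group.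

Step 6
Reactants: 8 4-formyl-3-hydroxy-5-methylphenyl 3,4-bis(benzyloxy)-6-methoxy-2-methylbenzoate
Product: 9 3-(benzyloxy)-4-formyl-5-methylphenyl 3,4-bis(benzyloxy)-6-methoxy-2-methylbenzoate
Conditions: BnBr (1.3 equiv), K2CO3 (1.5 equiv), DMF, rt to 40 °C
Reagents that add atoms: benzyl bromide, BrCc1ccccc1
Why: Williamson etherification of the chelated phenol under anhydrous carbonate conditions, which the sterically shielded aryl ester tolerates.

Step 7
Reactants: 9 3-(benzyloxy)-4-formyl-5-methylphenyl 3,4-bis(benzyloxy)-6-methoxy-2-methylbenzoate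
Product: 10 2-(benzyloxy)-4-{[3,4-bis(benzyloxy)-6-methoxy-2-methylbenzoyl]oxy}-6-methylbenzoic acid
Conditions: NaClO2, NaH2PO4, 2-methyl-2-butene (20 equiv), t-BuOH/THF/H2O, 0 °C to rt
Reagents that add atoms: sodium chlorite, [Na+].[O-]Cl=O
Why: Pinnick oxidation converts the hindered aryl aldehyde into the acid at buffered pH without touching the depside ester, and the alkene scavenges hypochlorous acid before it can chlorinate the electron-rich rings.

Step 8
Reactants: 11 orsellinic acid (2,4-dihydroxy-6-methylbenzoic acid)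
Product: 12 benzyl 2,4-dihydroxy-6-methylbenzoate
Conditions: BnBr (1.05 equiv), KHCO3 (1.2 equiv), DMF, rt
Reagents that add atoms: benzyl bromide, BrCc1ccccc1
Why: Hydrogencarbonate deprotonates only the carboxylic acid, so SN2 alkylation gives the benzyl ester selectively and room temperature avoids decarboxylation.

Step 9
Reactants: 10 2-(benzyloxy)-4-{[3,4-bis(benzyloxy)-6-methoxy-2-methylbenzoyl]oxy}-6-methylbenzoic acid; 12 benzyl 2,4-dihydroxy-6-methylbenzoate
Product: 14 benzyl 4-{[2-(benzyloxy)-4-{[3,4-bis(benzyloxy)-6-methoxy-2-methylbenzoyl]oxy}-6-methylbenzoyl]oxy}-2-hydroxy-6-methylbenzoate, via didepside acyl trifluoroacetate 13 (not isolated)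
Conditions: (CF3CO)2O (3 equiv), toluene, rt
Reagents that add atoms: none
Why: The same mixed-anhydride depside esterification; the 4-OH of 12 reacts because the 2-OH is chelated to the ester carbonyl, as in classical depside assembly with benzyl orsellinate.

Step 10
Reactants: 14 benzyl 4-{[2-(benzyloxy)-4-{[3,4-bis(benzyloxy)-6-methoxy-2-methylbenzoyl]oxy}-6-methylbenzoyl]oxy}-2-hydroxy-6-methylbenzoate
Product: 15 4-{[4-{[3,4-dihydroxy-6-methoxy-2-methylbenzoyl]oxy}-2-hydroxy-6-methylbenzoyl]oxy}-2-hydroxy-6-methylbenzoic acid (CNP0222366.0)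
Conditions: H2 (1 atm), 10% Pd/C, EtOAc/THF, rt
Reagents that add atoms: none
Why: Catalytic hydrogenolysis cleaves the three benzyl ethers and the benzyl ester in one operation, while aryl ester links and the aryl methyl ether are inert and the non-nucleophilic solvent prevents transesterification.

**Compound list**
1 | 3,4-dimethoxy-2-methylbenzoic acid | COc1ccc(C(=O)O)c(C)c1OC | starting material
2 | 3,4-dihydroxy-2-methylbenzoic acid | Cc1c(O)c(O)ccc1C(=O)O | intermediate
3 | benzyl 3,4-bis(benzyloxy)-2-methylbenzoate | Cc1c(OCc2ccccc2)c(OCc2ccccc2)ccc1C(=O)OCc1ccccc1 | intermediate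
4 | 3,4-bis(benzyloxy)-2-methylbenzoic acid | Cc1c(OCc2ccccc2)c(OCc2ccccc2)ccc1C(=O)O | intermediate
5 | 3,4-bis(benzyloxy)-6-methoxy-2-methylbenzoic acid | COc1cc(OCc2ccccc2)c(OCc2ccccc2)c(C)c1C(=O)O | intermediate
6 | 2,4-dihydroxy-6-methylbenzaldehyde (orcylaldehyde) | Cc1cc(O)cc(O)c1C=O | starting material
7 | 3,4-bis(benzyloxy)-6-methoxy-2-methylbenzoic trifluoroacetic anhydride | COc1cc(OCc2ccccc2)c(OCc2ccccc2)c(C)c1C(=O)OC(=O)C(F)(F)F | intermediate (not isolated)
8 | 4-formyl-3-hydroxy-5-methylphenyl 3,4-bis(benzyloxy)-6-methoxy-2-methylbenzoate | COc1cc(OCc2ccccc2)c(OCc2ccccc2)c(C)c1C(=O)Oc1cc(C)c(C=O)c(O)c1 | intermediate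
9 | 3-(benzyloxy)-4-formyl-5-methylphenyl 3,4-bis(benzyloxy)-6-methoxy-2-methylbenzoate | COc1cc(OCc2ccccc2)c(OCc2ccccc2)c(C)c1C(=O)Oc1cc(C)c(C=O)c(OCc2ccccc2)c1 | intermediate
10 | 2-(benzyloxy)-4-{[3,4-bis(benzyloxy)-6-methoxy-2-methylbenzoyl]oxy}-6-methylbenzoic acid | COc1cc(OCc2ccccc2)c(OCc2ccccc2)c(C)c1C(=O)Oc1cc(C)c(C(=O)O)c(OCc2ccccc2)c1 | intermediate
11 | orsellinic acid (2,4-dihydroxy-6-methylbenzoic acid) | Cc1cc(O)cc(O)c1C(=O)O | starting material
12 | benzyl 2,4-dihydroxy-6-methylbenzoate | Cc1cc(O)cc(O)c1C(=O)OCc1ccccc1 | intermediate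
13 | 2-(benzyloxy)-4-{[3,4-bis(benzyloxy)-6-methoxy-2-methylbenzoyl]oxy}-6-methylbenzoic trifluoroacetic anhydride | COc1cc(OCc2ccccc2)c(OCc2ccccc2)c(C)c1C(=O)Oc1cc(C)c(C(=O)OC(=O)C(F)(F)F)c(OCc2ccccc2)c1 | intermediate (not isolated)
14 | benzyl 4-{[2-(benzyloxy)-4-{[3,4-bis(benzyloxy)-6-methoxy-2-methylbenzoyl]oxy}-6-methylbenzoyl]oxy}-2-hydroxy-6-methylbenzoate | COc1cc(OCc2ccccc2)c(OCc2ccccc2)c(C)c1C(=O)Oc1cc(C)c(C(=O)Oc2cc(C)c(C(=O)OCc3ccccc3)c(O)c2)c(OCc2ccccc2)c1 | intermediate
15 | 4-{[4-{[3,4-dihydroxy-6-methoxy-2-methylbenzoyl]oxy}-2-hydroxy-6-methylbenzoyl]oxy}-2-hydroxy-6-methylbenzoic acid | COc1cc(O)c(O)c(C)c1C(=O)Oc1cc(C)c(C(=O)Oc2cc(C)c(C(=O)O)c(O)c2)c(O)c1 | target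

**Totals and risks**
Total step count: 10. Longest linear sequence: 9 steps (steps 1 to 7, then 9 and 10); step 8 is the side branch.

Three steps most likely to fail:

Step 4 (proposed new C–H methoxylation). The risks are acetoxylation instead of methoxylation, protodepalladation after β-hydride loss from a palladium methoxide, and oxidant damage to the benzyl ethers. The fallback sets out from 4 and comes back at 5, using known chemistry only. Acid 4 is hydroxylated under the established aerobic carboxylate-directed conditions (Pd(OAc)2, KOAc, 1,4-benzoquinone, O2 1 atm, DMA, 115 °C) to give 3,4-bis(benzyloxy)-6-hydroxy-2-methylbenzoic acid F1. Exhaustive Williamson methylation (MeI, K2CO3, DMF) then gives methyl 3,4-bis(benzyloxy)-6-methoxy-2-methylbenzoate F2, and the hindered methyl ester is cleaved with KOH in DMSO/H2O at 90 °C to return 5. The approach changes because oxygen enters as OH from O2 through a divalent/zerovalent palladium cycle and the methyl group arrives by classical O-alkylation, so no C–OMe reductive elimination is needed.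

Step 5 (first depside ester on the aldehyde-bearing resorcinol). The risks are the low nucleophilicity of the phenol para to the formyl group, side reactions of the aldehyde under acylium conditions, and C-acylation. The fallback sets out from 11 (with 5 as acyl partner) and comes back at 10, so it also bypasses steps 6 and 7. Orsellinic acid 11 is converted with allyl bromide and KHCO3 in DMF into allyl 2,4-dihydroxy-6-methylbenzoate F3, which carries ring B at the acid oxidation level. F3 is acylated at its 4-OH by acid 5 ((CF3CO)2O, toluene, through 7) to give allyl 4-{[3,4-bis(benzyloxy)-6-methoxy-2-methylbenzoyl]oxy}-2-hydroxy-6-methylbenzoate F4. Benzylation (BnBr, K2CO3, DMF) gives allyl 2-(benzyloxy)-4-{[3,4-bis(benzyloxy)-6-methoxy-2-methylbenzoyl]oxy}-6-methylbenzoate F5, and allyl transfer to morpholine with catalytic Pd(PPh3)4 in THF releases acid 10.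

Step 9 (second hindered depside ester). The risks are sluggish acylation by the doubly ortho-substituted acid 10 and acid-promoted scrambling of the existing A–B ester. The fallback sets out from 8 and comes back at 15, replacing acylium chemistry by base-mediated opening of a benzodioxinone. Aldehyde 8 is oxidised (NaClO2, NaH2PO4, 2-methyl-2-butene) to 4-{[3,4-bis(benzyloxy)-6-methoxy-2-methylbenzoyl]oxy}-2-hydroxy-6-methylbenzoic acid F6. Condensation with acetone ((CF3CO)2O, CF3CO2H, 0 °C to rt) gives 2,2,5-trimethyl-4-oxo-4H-1,3-benzodioxin-7-yl 3,4-bis(benzyloxy)-6-methoxy-2-methylbenzoate F7. The 4-phenoxide of 12 (NaH, THF, 0 °C to rt) opens the dioxinone at its carbonyl to give benzyl 4-{[4-{[3,4-bis(benzyloxy)-6-methoxy-2-methylbenzoyl]oxy}-2-hydroxy-6-methylbenzoyl]oxy}-2-hydroxy-6-methylbenzoate F8. Hydrogenolysis of F8 (H2, 10% Pd/C, EtOAc/THF) then gives 15.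

**Further compounds**
F1 | step 4 | 3,4-bis(benzyloxy)-6-hydroxy-2-methylbenzoic acid | Cc1c(OCc2ccccc2)c(OCc2ccccc2)cc(O)c1C(=O)O
F2 | step 4 | methyl 3,4-bis(benzyloxy)-6-methoxy-2-methylbenzoate | COC(=O)c1c(OC)cc(OCc2ccccc2)c(OCc2ccccc2)c1C
F3 | step 5 | allyl 2,4-dihydroxy-6-methylbenzoate | Cc1cc(O)cc(O)c1C(=O)OCC=C
F4 | step 5 | allyl 4-{[3,4-bis(benzyloxy)-6-methoxy-2-methylbenzoyl]oxy}-2-hydroxy-6-methylbenzoate | COc1cc(OCc2ccccc2)c(OCc2ccccc2)c(C)c1C(=O)Oc1cc(C)c(C(=O)OCC=C)c(O)c1
F5 | step 5 | allyl 2-(benzyloxy)-4-{[3,4-bis(benzyloxy)-6-methoxy-2-methylbenzoyl]oxy}-6-methylbenzoate | COc1cc(OCc2ccccc2)c(OCc2ccccc2)c(C)c1C(=O)Oc1cc(C)c(C(=O)OCC=C)c(OCc2ccccc2)c1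
F6 | step 9 | 4-{[3,4-bis(benzyloxy)-6-methoxy-2-methylbenzoyl]oxy}-2-hydroxy-6-methylbenzoic acid | COc1cc(OCc2ccccc2)c(OCc2ccccc2)c(C)c1C(=O)Oc1cc(C)c(C(=O)O)c(O)c1
F7 | step 9 | 2,2,5-trimethyl-4-oxo-4H-1,3-benzodioxin-7-yl 3,4-bis(benzyloxy)-6-methoxy-2-methylbenzoate | COc1cc(OCc2ccccc2)c(OCc2ccccc2)c(C)c1C(=O)Oc1cc(C)c2C(=O)OC(C)(C)Oc2c1
F8 | step 9 | benzyl 4-{[4-{[3,4-bis(benzyloxy)-6-methoxy-2-methylbenzoyl]oxy}-2-hydroxy-6-methylbenzoyl]oxy}-2-hydroxy-6-methylbenzoate | COc1cc(OCc2ccccc2)c(OCc2ccccc2)c(C)c1C(=O)Oc1cc(C)c(C(=O)Oc2cc(C)c(C(=O)OCc3ccccc3)c(O)c2)c(O)c1
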